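Ring A, a fully substituted benzene carrying oxygen at C5, C6, C7 and C8a, prenyl at C8 and the ring C carbon at C4a, is disconnected across C4a–C8a to a squarate-derived cyclobutenone. Heating the 2-prenyl-3-tert-butoxy-4-(methoxymethoxy)-4-(1-methoxyvinyl)cyclobutenone should open it to a dienylketene whose 6π electrocyclisation and enolisation deliver the arene in one operation, with every substituent in place, C8a–OH as the only free hydroxyl and C4a–H as the only ring hydrogen. Ring C is then annulated as a chromone and the C2 stereocentre is set by enantioselective conjugate arylation, before one acidic global deprotection.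

Key step: step 3

Remark: prenyl chloride replaces the bromide because allylic barium reagents form cleanly from chlorides, 4-(methoxymethoxy)phenylboronic acid and (R)-t-BuPyOx are assumed purchasable, and the racemic centres at C4 of the cyclobutenone and at the 1-ethoxyethyl acetal carbon are both erased before C2 is set.

Step 1
Reactants: 1 di-tert-butyl squarate; 2 prenyl chloride (1-chloro-3-methylbut-2-ene)
Product: 6 3-tert-butoxy-4-(3-methylbut-2-enyl)cyclobut-3-ene-1,2-dione, via prenylbarium chloride 3 (not isolated), via barium alkoxide adduct 4 (not isolated), via tertiary trifluoroacetate 5 (not isolated)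
Conditions: BaI2, lithium biphenylide (LiC12H10, 2 equiv), THF, rt; 2, −78 °C; 1, −78 °C; then (CF3CO)2O, −78 → 0 °C; aq. NaHCO3
Reagents that add atoms: none
Why: Allylic barium reagents add to ketone carbonyls through their unsubstituted (α) terminus, so 1,2-addition to one squarate carbonyl should install a linear prenyl group, and trifluoroacetylation of the alkoxide then triggers the known ionisation–transposition of squarate adducts, in which one tert-butyl group leaves as 2-methylpropene to give the 3-alkoxy-4-alkylcyclobutenedione.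

Step 2
Reactants: 6 3-tert-butoxy-4-(3-methylbut-2-enyl)cyclobut-3-ene-1,2-dione; 7 methyl vinyl ether
Product: 10 racemic 3-tert-butoxy-4-(methoxymethoxy)-4-(1-methoxyvinyl)-2-(3-methylbut-2-enyl)cyclobut-2-en-1-one, via 1-methoxyvinyllithium 8 (not isolated), via lithium alkoxide 9 (not isolated)
Conditions: 7, t-BuLi, THF, −78 → 0 °C; then 6, −78 °C; then MOMCl, DMPU, −78 → −20 °C
Reagents that add atoms: chloromethyl methyl ether, COCCl
Why: α-Lithiation of the vinyl ether and 1,2-addition to the more ketone-like carbonyl (the one next to the tert-butoxy-bearing carbon, not the vinylogous ester carbonyl) follows the established regiochemistry of 3-alkoxy-4-alkylcyclobutenediones, and Williamson-type O-alkylation of the tertiary lithium alkoxide with MOMCl caps the carbinol oxygen, the new quaternary centre being racemic and destroyed in step 3.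

Step 3
Reactants: 10 racemic 3-tert-butoxy-4-(methoxymethoxy)-4-(1-methoxyvinyl)-2-(3-methylbut-2-enyl)cyclobut-2-en-1-one
Product: 13 3-tert-butoxy-5-methoxy-4-(methoxymethoxy)-2-(3-methylbut-2-enyl)phenol, via dienylketene 11 (not isolated), via cyclohexadienone 12 (not isolated)
Conditions: toluene (0.02 M, degassed, base-washed glassware), 105 °C, Ar
Reagents that add atoms: none
Why: Thermal conrotatory 4π electrocyclic opening of the C1–C4 bond of the cyclobutenone gives dienylketene 11, whose ketene carbon (future C8a) bonds to the methylene terminus of the methoxyvinyl group (future C4a), and enolisation of cyclohexadienone 12 gives the phenol. The closest known reaction type is the thermal ring expansion of 4-alkenyl-4-oxycyclobutenones from squaric esters to highly oxygenated phenols and hydroquinone monoethers (Moore rearrangement). Ring A is closed by a thermal disrotatory 6π electrocyclisation that forms the C4a–C8a bond, and no stereocentre is created, the racemic quaternary carbon of 10 becoming the sp2 carbon C6. The step needs torquoselectivity, the methoxyvinyl group having to rotate inward to give the (Z)-dienylketene, and this is secured by the strong preference of the C4 oxygen donor (the methoxymethoxy group) for outward rotation. Capping that oxygen as an ether blocks oxidation to a quinone and leaves the ketene-derived C8a hydroxyl as the only free phenol, while high dilution suppresses intermolecular trapping of the ketene.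

Step 4
Reactants: 13 3-tert-butoxy-5-methoxy-4-(methoxymethoxy)-2-(3-methylbut-2-enyl)phenol
Product: 14 racemic 1-tert-butoxy-3-(1-ethoxyethoxy)-5-methoxy-6-(methoxymethoxy)-2-(3-methylbut-2-enyl)benzene
Conditions: ethyl vinyl ether, PPTS (5 mol%), CH2Cl2, 0 °C → rt
Reagents that add atoms: ethyl vinyl ether, CCOC=C
Why: Buffered acid-catalysed addition of the phenol to the vinyl ether (acetal protection) masks the C8a hydroxyl as a 1-ethoxyethyl ether that directs metalation and can later be removed without touching the MOM and aryl tert-butyl ethers, its acetal carbon being a racemic centre of no consequence.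

Step 5
Reactants: 14 racemic 1-tert-butoxy-3-(1-ethoxyethoxy)-5-methoxy-6-(methoxymethoxy)-2-(3-methylbut-2-enyl)benzene; 15 N-methoxy-N-methylacetamide
Product: 18 1-[4-tert-butoxy-2-(1-ethoxyethoxy)-6-methoxy-5-(methoxymethoxy)-3-(3-methylbut-2-enyl)phenyl]ethanone (racemic at the acetal carbon), via aryllithium 16 (not isolated), via tetrahedral lithium adduct 17 (not isolated)
Conditions: n-BuLi, THF, 0 °C; then 15, −78 → 0 °C; aq. NH4Cl
Reagents that add atoms: none
Why: Directed ortho-metalation removes the only ring hydrogen (C4a–H), which is flanked and cooperatively activated by the acetal and methoxy oxygens, and Weinreb amide acylation of the aryllithium stops at the ketone because the chelated tetrahedral adduct persists until work-up.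

Step 6
Reactants: 18 1-[4-tert-butoxy-2-(1-ethoxyethoxy)-6-methoxy-5-(methoxymethoxy)-3-(3-methylbut-2-enyl)phenyl]ethanone; 19 N,N-dimethylformamide dimethyl acetal
Product: 20 (E)-1-[4-tert-butoxy-2-(1-ethoxyethoxy)-6-methoxy-5-(methoxymethoxy)-3-(3-methylbut-2-enyl)phenyl]-3-(dimethylamino)prop-2-en-1-one
Conditions: 19 (5 equiv), toluene, 100 °C
Reagents that add atoms: none
Why: Condensation of the methyl ketone with the amide acetal (enaminone formation) adds the carbon that becomes C2 under neutral conditions that none of the protecting groups or the prenyl group should feel.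

Step 7
Reactants: 20 (E)-1-[4-tert-butoxy-2-(1-ethoxyethoxy)-6-methoxy-5-(methoxymethoxy)-3-(3-methylbut-2-enyl)phenyl]-3-(dimethylamino)prop-2-en-1-one
Product: 22 7-tert-butoxy-5-methoxy-6-(methoxymethoxy)-8-(3-methylbut-2-enyl)-4H-chromen-4-one, via hydroxyaryl enaminone 21 (not isolated)
Conditions: AcOH–THF–H2O (4:2:1), 50–60 °C
Reagents that add atoms: none
Why: Mild acid hydrolysis of the 1-ethoxyethyl acetal frees the C8a hydroxyl, which adds to the protonated enaminone and expels dimethylamine (addition–elimination chromone synthesis), closing ring C through O1–C2 in a medium too weakly acidic to cleave the MOM or aryl tert-butyl ethers.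

Step 8
Reactants: 22 7-tert-butoxy-5-methoxy-6-(methoxymethoxy)-8-(3-methylbut-2-enyl)-4H-chromen-4-one
Product: 24 7-tert-butoxy-5-hydroxy-6-(methoxymethoxy)-8-(3-methylbut-2-enyl)-4H-chromen-4-one, via magnesium phenoxide chelate 23 (not isolated)
Conditions: MgI2·OEt2 (2.5 equiv), THF, 50 °C; aq. NH4Cl
Reagents that add atoms: none
Why: In this chelation-controlled ether cleavage MgI2 binds the C4 carbonyl and the peri methoxy oxygen and iodide removes the methyl group by SN2 attack, a selectivity well known for methoxy groups ortho or peri to a carbonyl and used here before any stereocentre exists.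

Step 9
Reactants: 24 7-tert-butoxy-5-hydroxy-6-(methoxymethoxy)-8-(3-methylbut-2-enyl)-4H-chromen-4-one
Product: 25 7-tert-butoxy-5,6-bis(methoxymethoxy)-8-(3-methylbut-2-enyl)-4H-chromen-4-one
Conditions: MOMCl (excess), iPr2NEt, Bu4NI (cat.), CH2Cl2, 40 °C
Reagents that add atoms: chloromethyl methyl ether, COCCl
Why: O-Alkylation of the chelated phenol (MOM protection) replaces the robust methyl ether by an acetal that falls in the final acid step, and the excess reagent would also re-cap the C6 oxygen should the Lewis acid of step 8 have bared it.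

Step 10
Reactants: 25 7-tert-butoxy-5,6-bis(methoxymethoxy)-8-(3-methylbut-2-enyl)-4H-chromen-4-one; 26 4-(methoxymethoxy)phenylboronic acid
Product: 27 (2S)-7-tert-butoxy-5,6-bis(methoxymethoxy)-2-[4-(methoxymethoxy)phenyl]-8-(3-methylbut-2-enyl)-2,3-dihydro-4H-chromen-4-one
Conditions: Pd(OCOCF3)2 (5 mol%), (R)-t-BuPyOx [(R)-4-tert-butyl-2-(pyridin-2-yl)-4,5-dihydrooxazole] (6 mol%), NH4PF6 (30 mol%), H2O (5 equiv), 26 (2 equiv), ClCH2CH2Cl, 60 °C
Reagents that add atoms: none
Why: This is the enantioselective conjugate addition of an arylboronic acid to a chromone under a cationic divalent palladium–pyridinooxazoline catalyst (transmetalation, enantiodetermining carbopalladation of C2=C3, base-free protonolysis of the palladium enolate), in which the ligand's tert-butyl group controls the C2 configuration and the (R)-ligand is chosen as the enantiomer expected to deliver the aryl group to the face that gives 2S, an assignment to be verified by circular dichroism.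

Step 11
Reactants: 27 (2S)-7-tert-butoxy-5,6-bis(methoxymethoxy)-2-[4-(methoxymethoxy)phenyl]-8-(3-methylbut-2-enyl)-2,3-dihydro-4H-chromen-4-one
Product: 28 nirurinetin, (2S)-5,6,7-trihydroxy-2-(4-hydroxyphenyl)-8-(3-methylbut-2-enyl)-2,3-dihydro-4H-chromen-4-one
Conditions: 3 M aq. HCl, MeOH (degassed), 50 °C, Ar
Reagents that add atoms: none
Why: Acid-catalysed solvolysis of the three MOM acetals and of the hindered, electron-rich C7 tert-butyl ether (global deprotection) should release all four hydroxyls in one operation under conditions of the kind used for MOM-protected prenylflavanones, which, kept below reflux and free of oxygen, should spare the prenyl double bond, the pyrogallol unit and the base-sensitive but acid-tolerant C2 stereocentre.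

Compound list
1 | di-tert-butyl squarate (3,4-di-tert-butoxycyclobut-3-ene-1,2-dione) | CC(C)(C)OC1=C(OC(C)(C)C)C(=O)C1=O | starting material
2 | prenyl chloride (1-chloro-3-methylbut-2-ene) | CC(C)=CCCl | starting material
3 | prenylbarium chloride | CC(C)=CC[Ba]Cl | intermediate
4 | chlorobarium 2,3-di-tert-butoxy-1-(3-methylbut-2-enyl)-4-oxocyclobut-2-en-1-olate (racemic) | CC(C)=CCC1([O-])C(OC(C)(C)C)=C(OC(C)(C)C)C1=O.[Ba+2].[Cl-] | intermediate
5 | 2,3-di-tert-butoxy-1-(3-methylbut-2-enyl)-4-oxocyclobut-2-en-1-yl trifluoroacetate (racemic) | CC(C)=CCC1(OC(=O)C(F)(F)F)C(OC(C)(C)C)=C(OC(C)(C)C)C1=O | intermediate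
6 | 3-tert-butoxy-4-(3-methylbut-2-enyl)cyclobut-3-ene-1,2-dione | CC(C)=CCC1=C(OC(C)(C)C)C(=O)C1=O | intermediate
7 | methyl vinyl ether | COC=C | starting material
8 | 1-methoxyvinyllithium | [Li]C(=C)OC | intermediate
9 | lithium 2-tert-butoxy-1-(1-methoxyvinyl)-3-(3-methylbut-2-enyl)-4-oxocyclobut-2-en-1-olate (racemic) | CC(C)=CCC1=C(OC(C)(C)C)C([O-])(C(OC)=C)C1=O.[Li+] | intermediate
10 | racemic 3-tert-butoxy-4-(methoxymethoxy)-4-(1-methoxyvinyl)-2-(3-methylbut-2-enyl)cyclobut-2-en-1-one | CC(C)=CCC1=C(OC(C)(C)C)C(OCOC)(C(OC)=C)C1=O | intermediate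
11 | (Z)-dienylketene, (3Z)-3-tert-butoxy-5-methoxy-4-(methoxymethoxy)-2-(3-methylbut-2-enyl)hexa-1,3,5-trien-1-one | O=C=C(CC=C(C)C)/C(OC(C)(C)C)=C(OCOC)\C(OC)=C | intermediate
12 | 3-tert-butoxy-5-methoxy-4-(methoxymethoxy)-2-(3-methylbut-2-enyl)cyclohexa-2,4-dien-1-one | CC(C)=CCC1=C(OC(C)(C)C)C(OCOC)=C(OC)CC1=O | intermediate
13 | 3-tert-butoxy-5-methoxy-4-(methoxymethoxy)-2-(3-methylbut-2-enyl)phenol | CC(C)=CCc1c(O)cc(OC)c(OCOC)c1OC(C)(C)C | intermediate
14 | racemic 1-tert-butoxy-3-(1-ethoxyethoxy)-5-methoxy-6-(methoxymethoxy)-2-(3-methylbut-2-enyl)benzene | CC(C)=CCc1c(OC(C)OCC)cc(OC)c(OCOC)c1OC(C)(C)C | intermediate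
15 | N-methoxy-N-methylacetamide | CC(=O)N(C)OC | starting material
16 | [4-tert-butoxy-2-(1-ethoxyethoxy)-6-methoxy-5-(methoxymethoxy)-3-(3-methylbut-2-enyl)phenyl]lithium | CC(C)=CCc1c(OC(C)OCC)c([Li])c(OC)c(OCOC)c1OC(C)(C)C | intermediate
17 | lithium 1-[4-tert-butoxy-2-(1-ethoxyethoxy)-6-methoxy-5-(methoxymethoxy)-3-(3-methylbut-2-enyl)phenyl]-1-[methoxy(methyl)amino]ethanolate | CC(C)=CCc1c(OC(C)OCC)c(C(C)([O-])N(C)OC)c(OC)c(OCOC)c1OC(C)(C)C.[Li+] | intermediate
18 | 1-[4-tert-butoxy-2-(1-ethoxyethoxy)-6-methoxy-5-(methoxymethoxy)-3-(3-methylbut-2-enyl)phenyl]ethanone | CC(C)=CCc1c(OC(C)OCC)c(C(C)=O)c(OC)c(OCOC)c1OC(C)(C)C | intermediate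
19 | N,N-dimethylformamide dimethyl acetal | COC(OC)N(C)C | starting material
20 | (E)-1-[4-tert-butoxy-2-(1-ethoxyethoxy)-6-methoxy-5-(methoxymethoxy)-3-(3-methylbut-2-enyl)phenyl]-3-(dimethylamino)prop-2-en-1-one | CC(C)=CCc1c(OC(C)OCC)c(C(=O)/C=C/N(C)C)c(OC)c(OCOC)c1OC(C)(C)C | intermediate
21 | (E)-1-[4-tert-butoxy-2-hydroxy-6-methoxy-5-(methoxymethoxy)-3-(3-methylbut-2-enyl)phenyl]-3-(dimethylamino)prop-2-en-1-one | CC(C)=CCc1c(O)c(C(=O)/C=C/N(C)C)c(OC)c(OCOC)c1OC(C)(C)C | intermediate
22 | 7-tert-butoxy-5-methoxy-6-(methoxymethoxy)-8-(3-methylbut-2-enyl)-4H-chromen-4-one | CC(C)=CCc1c(OC(C)(C)C)c(OCOC)c(OC)c2c1OC=CC2=O | intermediate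
23 | iodomagnesium 7-tert-butoxy-6-(methoxymethoxy)-8-(3-methylbut-2-enyl)-4-oxo-4H-chromen-5-olate | CC(C)=CCc1c(OC(C)(C)C)c(OCOC)c([O-])c2c1OC=CC2=O.[Mg+2].[I-] | intermediate
24 | 7-tert-butoxy-5-hydroxy-6-(methoxymethoxy)-8-(3-methylbut-2-enyl)-4H-chromen-4-one | CC(C)=CCc1c(OC(C)(C)C)c(OCOC)c(O)c2c1OC=CC2=O | intermediate
25 | 7-tert-butoxy-5,6-bis(methoxymethoxy)-8-(3-methylbut-2-enyl)-4H-chromen-4-one | CC(C)=CCc1c(OC(C)(C)C)c(OCOC)c(OCOC)c2c1OC=CC2=O | intermediate
26 | 4-(methoxymethoxy)phenylboronic acid | OB(O)c1ccc(OCOC)cc1 | starting material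
27 | (2S)-7-tert-butoxy-5,6-bis(methoxymethoxy)-2-[4-(methoxymethoxy)phenyl]-8-(3-methylbut-2-enyl)-2,3-dihydro-4H-chromen-4-one | CC(C)=CCc1c(OC(C)(C)C)c(OCOC)c(OCOC)c2c1O[C@H](c1ccc(OCOC)cc1)CC2=O | intermediate
28 | nirurinetin, (2S)-5,6,7-trihydroxy-2-(4-hydroxyphenyl)-8-(3-methylbut-2-enyl)-2,3-dihydro-4H-chromen-4-one | CC(C)=CCc1c(O)c(O)c(O)c2c1O[C@H](c1ccc(O)cc1)CC2=O | target

Total step count: 11
Longest linear sequence: 11 steps (1 → 28)

Steps most likely to fail

1. Step 1. The allylic barium reagent may attack through its substituted terminus, giving a 1,1-dimethylallyl carbinol, or may transfer an electron to the easily reduced squarate instead of adding. The fallback sets out from 1. Allylmagnesium bromide in THF at −78 °C, followed by (CF3CO)2O in the same flask, should give, through the bromomagnesium alkoxide adduct F1 and its tertiary trifluoroacetate F2, 4-allyl-3-tert-butoxycyclobut-3-ene-1,2-dione F3. Olefin cross-metathesis of F3 with 2-methylbut-2-ene (second-generation Grubbs catalyst, CH2Cl2, 40 °C) then turns the allyl group into prenyl and returns to the route at 6.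

2. Step 10. Carbopalladation of the electron-rich, fully substituted chromone may be slow, protodeboronation may outrun it, or the catalyst may discriminate poorly between the two faces. The fallback sets out from 25. Copper-mediated conjugate addition of 4-(methoxymethoxy)phenylmagnesium bromide in the presence of Me3SiCl (CuBr·SMe2, THF, −78 °C) should give the racemic silyl enol ether F7. Hydrolysis on work-up would give the racemic flavanone, that is 27 together with its (2R)-enantiomer F8, and preparative chromatography on a polysaccharide-based chiral stationary phase separates the two and returns to the route at 27.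

3. Step 5. Deprotonation may occur at the benzylic–allylic methylene of the prenyl group instead of at C4a, or the hindered aryllithium may take a proton from the acetamide instead of acylating. The fallback sets out from phenol 13 and needs no protecting group. Magnesium-mediated ortho-formylation (MgCl2, Et3N, paraformaldehyde, MeCN, reflux) should give 4-tert-butoxy-2-hydroxy-6-methoxy-5-(methoxymethoxy)-3-(3-methylbut-2-enyl)benzaldehyde F4. Addition of MeMgBr (THF, −78 → 0 °C) gives the racemic benzylic carbinol F5, and MnO2 (CH2Cl2, rt) oxidises it to the 2-hydroxyacetophenone F6. Condensation of F6 with N,N-dimethylformamide dimethyl acetal returns to the route at 21, which is cyclised to 22 under the conditions of step 7.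

Further compounds
F1 | step 1 | bromomagnesium 2,3-di-tert-butoxy-4-oxo-1-(prop-2-enyl)cyclobut-2-en-1-olate (racemic) | C=CCC1([O-])C(OC(C)(C)C)=C(OC(C)(C)C)C1=O.[Mg+2].[Br-]
F2 | step 1 | 2,3-di-tert-butoxy-4-oxo-1-(prop-2-enyl)cyclobut-2-en-1-yl trifluoroacetate (racemic) | C=CCC1(OC(=O)C(F)(F)F)C(OC(C)(C)C)=C(OC(C)(C)C)C1=O
F3 | step 1 | 4-allyl-3-tert-butoxycyclobut-3-ene-1,2-dione | C=CCC1=C(OC(C)(C)C)C(=O)C1=O
F4 | step 5 | 4-tert-butoxy-2-hydroxy-6-methoxy-5-(methoxymethoxy)-3-(3-methylbut-2-enyl)benzaldehyde | CC(C)=CCc1c(O)c(C=O)c(OC)c(OCOC)c1OC(C)(C)C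
F5 | step 5 | racemic 1-[4-tert-butoxy-2-hydroxy-6-methoxy-5-(methoxymethoxy)-3-(3-methylbut-2-enyl)phenyl]ethanol | CC(C)=CCc1c(O)c(C(C)O)c(OC)c(OCOC)c1OC(C)(C)C
F6 | step 5 | 1-[4-tert-butoxy-2-hydroxy-6-methoxy-5-(methoxymethoxy)-3-(3-methylbut-2-enyl)phenyl]ethanone | CC(C)=CCc1c(O)c(C(C)=O)c(OC)c(OCOC)c1OC(C)(C)C
F7 | step 10 | racemic 7-tert-butoxy-5,6-bis(methoxymethoxy)-2-[4-(methoxymethoxy)phenyl]-8-(3-methylbut-2-enyl)-4-(trimethylsilyloxy)-2H-chromene | CC(C)=CCc1c(OC(C)(C)C)c(OCOC)c(OCOC)c2c1OC(c1ccc(OCOC)cc1)C=C2O[Si](C)(C)C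
F8 | step 10 | (2R)-7-tert-butoxy-5,6-bis(methoxymethoxy)-2-[4-(methoxymethoxy)phenyl]-8-(3-methylbut-2-enyl)-2,3-dihydro-4H-chromen-4-one | CC(C)=CCc1c(OC(C)(C)C)c(OCOC)c(OCOC)c2c1O[C@@H](c1ccc(OCOC)cc1)CC2=O
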